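## The problem

The target is an eremophilane: a trans-fused decalin (ring A = C1–C5 and C10, ring B = C5–C10) with methyl groups on C4 and C5, an isopropylidene on C7 conjugated to a C8 ketone, a hydroxyl on C9 and a (2E,4E,6E)-5-methyldodeca-2,4,6-trienoate on O3. Five stereocentres have to be set: C3 (O, α), C4 (CH3, β), C5 (quaternary, CH3 β), C9 (OH, α) and C10 (H, α). C3, C4 and C5 are contiguous, so a ring A piece that already holds C3 and C4 can pass its configuration to C5. The axial C5 methyl then shields the β face of ring B and can steer both C10 and C9. The fragile parts are the α-ketol (base can epimerise it or shift the ketone), the cross-conjugated enone (deconjugation) and the trienoate, which survives neither dissolving metal, hydrogenation nor organometallic reagents and must therefore arrive late. The hydroxyls on C3 and C9 should never be free together if the acyl group is to go to O3 alone, and the trisubstituted C4=C5 alkene of the acid needs its own geometric control. A cycloaddition is possible because of the pattern of ring B: the quaternary C5 lies between C4 and the ring-fusion carbon C10, and the oxygenated C8 sits directly beside C7, which carries the three-carbon unit. Read backwards, C8=C9–C10=C5 is a 1-oxygenated diene anchored on ring A and C6=C7 is an acrylate, joined in the ortho sense.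

## Retrosynthesis

The last bond to be made is C9–O. Removing it from 30 gives the enone ester 28, in which C9 is the only α-carbon of the C8 ketone that carries hydrogen, because C7 is part of the isopropylidene. Enolate hydroxylation therefore has no regiochemical choice, and the axial C5 methyl leaves only the α face of C9 open. Cutting the ester first would leave a 3,9-diol with two equatorial secondary hydroxyls to tell apart, or cost a protection and a deprotection at O9. The forward step asks that an amide base takes the C9 proton faster than it touches the trienoate.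

The ester C–O bond of 28 is cut next, giving alcohol 22 and acid 26. This is the convergent cut and keeps the triene away from every reductive and organometallic step. Acid 26 goes back through its ethyl ester 25 to enone 23 and phosphonate 24 by cutting the C4=C5 alkene of the chain, so that both existing E alkenes are bought in. The forward reactions must acylate a secondary alcohol flanked by the C4 methyl and must favour the E trisubstituted alkene.

Alcohol 22 comes from its silyl ether 21. The C7=C11 double bond of 21 is cut back to the β-hydroxy ketone 19 (dehydration), 19 to diol 18 (oxidation of the secondary alcohol only), and the C9–H and C10–H bonds of 18 to the allylic diol 17. This order is preferred to a dissolving-metal reduction of an enone for two reasons. The 8α-hydroxyl of 17 stands on the face where the C10 hydrogen is needed, so a hydroxyl-directed hydrogenation gives the trans ring fusion. A β-hydroxy enone would also be open to retro-aldol cleavage in lithium–ammonia. Diol 17 arises from 16 by loss of the triethylsilyl group, and the two C11–CH3 bonds of 16 are cut to ester 14.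

Octalin 14 is cut at C5–C6 and C7–C8 to the ring A dienol ether 12 and methyl acrylate 13. Against the annulation-type cut (C5–C6 and C9–C10), this one delivers the C8 oxygen and the C7 carbon substituent together, with the regiochemistry fixed by the diene. It also forms the quaternary centre by joining the hindered diene terminus to an unsubstituted CH2. The precursor is a monocycle with two stereocentres instead of a bicycle with five. The forward reaction has to find the α face of C5 and has to tolerate a methyl group on the inside of the diene.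

Dienol ether 12 is cut at O–Si to aldehyde 11, whose C9 protons are both allylic and α to the carbonyl, so the diene can only form in one position. Aldehyde 11 comes from the ethyl enol ether 10 by hydrolysis, and the C9–C10 bond of 10 is cut to enol triflate 8 and the boronate 9. The sp2–sp2 coupling is preferred to an aldol or Wittig construction because it keeps the tetrasubstituted C5=C10 alkene where it is.

Triflate 8 is cut at C4–CH3 and O–S to the methyl enone 6: conjugate addition anti to the silyloxy group sets C4, and the enolate so formed is the one needed for the triflate, which avoids the regiochemical question of enolising a 2,3-dimethylcyclohexanone. Enone 6 is taken back to the iodoenone 5 and the parent enone 4 (C5–CH3 bond), and 4 through the silyl enol ether 3 to the symmetric ketone 1, where an enantioselective deprotonation introduces C3.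

## Roads not taken

Alternative 1: The cut is at C9–C10 and C4–C5, opening both rings to the acyclic keto-aldehyde silyl enol ether A1. Forward, Cu(OTf)2 with a chiral bis(oxazoline) (SnCl4 for racemic work) would chelate the C8/C9 dicarbonyl, the E alkene would attack C9 through C10, and the enol ether carbon C4 would capture the C5 cation to give the hydroxy dione A2. Its merit is large: both rings and four stereocentres (C4, C5, C9, C10) in one catalytic step from an achiral chain, with the C8 ketone, the 9α-hydroxyl and the trans fusion already in place. In steps to the bicyclic core it is clearly better than the chosen plan. Its weak points for this target are: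
- One event must control the enantioface at C9, the chair folding and the enol ether geometry; the tertiary C5 cation can eliminate or be trapped by the C8 oxygen; and the 1,2-dicarbonyl is prone to hydration.
- A2 carries two ketones. The C3 ketone must become the equatorial 3α-alcohol although a hydride entering from the open α face would give the axial epimer, and equilibrating conditions would endanger the α-ketol.
- The C7 aldol with acetone must then find C8 beside a second enolisable ketone, and O3 must again be told from O9.

The chosen plan is longer, but each centre is set by one separately understood event and O3 and O8 are differentiated from the first step.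

Alternative 2: The cut is at C4–C5 and C1–C10, so ring A is built onto ring B. Forward, (BINOLate)TiCl2 would catalyse addition of the methyl-bearing double bond of the quinone A3 to the silyloxy diene A4, giving the cis-fused endo adduct A5. As a cycloaddition it is the better reaction: a quinone is a far stronger dienophile than an acrylate, the methoxy group steers the diene to the right double bond, and the catalyst supplies the absolute configuration, so no chiral ring A has to be made. The weak points lie after the key step:
- A5 has the C4 methyl α, so C4 must be epimerised.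
- A5 carries the C10 hydrogen β, so C10 must be epimerised too.
- Ring B has one oxygen too many: the neopentyl C6 ketone has to be removed.
- The 8-methoxy enedione must be converted into the 9α-hydroxy 8-ketone with the isopropylidene on C7, which means several regiocontrolled redox steps.

The chosen plan has a slower cycloaddition and a longer route to its diene. In return, every atom and functional group of its adduct 14 is used, and the C4 configuration is right from the start.

Alternative 3: The cut is at C3–C4 and C5–C10 of the trans-octalin A7, leading to the acyclic trienal A6. Forward, Me2AlCl or heat would add the (E)-β-methyl enal to the (E,E)-1-acyloxy diene and close rings A and B at once. In one respect this is better than the chosen plan: the trans ring fusion and the quaternary C5 come out of the cycloaddition itself, with the C9 oxygen and a masked C8 ketone already present, whereas the chosen plan needs step 12 to set C10. The weak points are: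
- The dienophile is a β,β-disubstituted enal and the diene only a 1-acyloxy diene, so reactivity is doubtful.
- All control rests on the single C9 stereocentre in the tether.
- A7 has the C3 oxygen β, so it must be inverted next to a substituted C4.
- The C4 formyl group has to be reduced to methyl, the C1=C2 alkene hydrogenated, the dithiane removed and the isopropylidene still added.
- A6 is itself a long linear target.

The chosen plan sets C3 and C4 correctly in a simple ring and uses the cycloaddition only for what it does well, the ortho pattern of ring B.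

Key step: step 9

Convention: bicyclic compounds are named on the eremophilane skeleton (decalin C1–C10, methyls on C4 and C5, C11 with C12 and C13 on C7); β is the face of the C5 methyl.

Assumption: lithium bis[(S)-1-phenylethyl]amide is taken to remove the proton that leads to the (R)-enol ether 3, by analogy with the sense this amide family shows with 4-tert-butylcyclohexanone; if the sense is opposite, the (R,R)-amide is used and nothing else changes.

## Steps

Step 1
Reactants: 1 4-(tert-butyldimethylsilyloxy)cyclohexan-1-one
Product: 3 (R)-tert-butyldimethyl{[4-(trimethylsilyloxy)cyclohex-3-en-1-yl]oxy}silane, via lithium enolate 2 (not isolated)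
Conditions: lithium bis[(S)-1-phenylethyl]amide (amine, n-BuLi), LiCl, Me3SiCl, THF, −78 °C
Reagents that add atoms: chlorotrimethylsilane, C[Si](C)(C)Cl
Why: Enantioselective deprotonation of a prochiral 4-substituted cyclohexanone by a C2-symmetric chiral lithium amide with in situ silyl trapping; the base distinguishes the two enantiotopic α-methylenes and so creates the future C3 centre.

Step 2
Reactants: 3 (R)-tert-butyldimethyl{[4-(trimethylsilyloxy)cyclohex-3-en-1-yl]oxy}silane
Product: 4 (R)-4-(tert-butyldimethylsilyloxy)cyclohex-2-en-1-one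
Conditions: Pd(OAc)2 (cat.), O2 (1 atm), DMSO, rt
Reagents that add atoms: none
Why: Saegusa oxidation of a regiodefined silyl enol ether; the double bond enters on the side fixed in step 1 and the neutral medium does not enolise toward the silyloxy carbon.

Step 3
Reactants: 4 (R)-4-(tert-butyldimethylsilyloxy)cyclohex-2-en-1-one
Product: 5 (R)-4-(tert-butyldimethylsilyloxy)-2-iodocyclohex-2-en-1-one
Conditions: iodine, pyridine, CH2Cl2, 0 °C → rt
Reagents that add atoms: iodine, [I][I]
Why: α-Iodination of a cyclic enone by iodine–pyridine (conjugate addition of pyridine, iodination of the enolate, elimination); the weak base leaves the γ-stereocentre alone.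

Step 4
Reactants: 5 (R)-4-(tert-butyldimethylsilyloxy)-2-iodocyclohex-2-en-1-one
Product: 6 (R)-4-(tert-butyldimethylsilyloxy)-2-methylcyclohex-2-en-1-one
Conditions: SnMe4, PdCl2(PhCN)2 (cat.), AsPh3, CuI, NMP, 80 °C
Reagents that add atoms: tetramethylstannane, C[Sn](C)(C)C
Why: Stille coupling of an α-iodoenone; the base-free conditions avoid dienolate formation and with it loss of the silyloxy-bearing centre.

Step 5
Reactants: 6 (R)-4-(tert-butyldimethylsilyloxy)-2-methylcyclohex-2-en-1-one
Product: 8 (3R,4R)-4-(tert-butyldimethylsilyloxy)-2,3-dimethylcyclohex-1-en-1-yl trifluoromethanesulfonate, via lithium enolate 7 (not isolated)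
Conditions: Me2CuLi (from MeLi, CuI), Et2O, −78 → −20 °C; then N-(5-chloropyridin-2-yl)triflimide, THF, −78 → 0 °C
Reagents that add atoms: lithium dimethylcuprate, [Li+].C[Cu-]C; N-(5-chloropyridin-2-yl)-1,1,1-trifluoro-N-(trifluoromethylsulfonyl)methanesulfonamide, O=S(=O)(N(c1ccc(Cl)cn1)S(=O)(=O)C(F)(F)F)C(F)(F)F
Why: Cuprate conjugate addition anti to the γ-silyloxy group sets the C4 methyl trans to O3, and O-triflation of the enolate formed in that event fixes the tetrasubstituted C5=C10 double bond without any enolate equilibration.

Step 6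
Reactants: 8 (3R,4R)-4-(tert-butyldimethylsilyloxy)-2,3-dimethylcyclohex-1-en-1-yl trifluoromethanesulfonate; 9 (E)-2-(2-ethoxyvinyl)-4,4,5,5-tetramethyl-1,3,2-dioxaborolane
Product: 10 tert-butyl({(1R,2R)-4-[(E)-2-ethoxyvinyl]-2,3-dimethylcyclohex-3-en-1-yl}oxy)dimethylsilane
Conditions: Pd(PPh3)4 (cat.), K3PO4, 1,4-dioxane/H2O, 70 °C
Reagents that add atoms: none
Why: Suzuki–Miyaura coupling of an enol triflate with an alkenylboronate, which forms the C9–C10 bond with retention of both alkene geometries.

Step 7
Reactants: 10 tert-butyl({(1R,2R)-4-[(E)-2-ethoxyvinyl]-2,3-dimethylcyclohex-3-en-1-yl}oxy)dimethylsilane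
Product: 11 2-[(3R,4R)-4-(tert-butyldimethylsilyloxy)-2,3-dimethylcyclohex-1-en-1-yl]acetaldehyde
Conditions: oxalic acid, THF/H2O, 0 °C → rt
Reagents that add atoms: water, O
Why: Mild acid hydrolysis of an enol ether; kinetic protonation at C9, which is less hindered than the fully substituted C5, gives the β,γ-unsaturated aldehyde, and the weak acid spares the tert-butyldimethylsilyl ether.

Step 8
Reactants: 11 2-[(3R,4R)-4-(tert-butyldimethylsilyloxy)-2,3-dimethylcyclohex-1-en-1-yl]acetaldehyde
Product: 12 tert-butyl({(1R,2R)-2,3-dimethyl-4-[(E)-2-(triethylsilyloxy)vinyl]cyclohex-3-en-1-yl}oxy)dimethylsilane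
Conditions: Et3SiOTf, Et3N, Et2O, −78 → 0 °C
Reagents that add atoms: triethylsilyl trifluoromethanesulfonate, CC[Si](CC)(CC)OS(=O)(=O)C(F)(F)F
Why: Soft enolisation of an aldehyde with a silyl triflate and an amine; only the doubly activated C9 protons can be removed, so the diene position is fixed, and the E enol ether should prevail because the Z isomer presses the silyloxy group against the tetrasubstituted ring alkene.

Step 9
Reactants: 12 tert-butyl({(1R,2R)-2,3-dimethyl-4-[(E)-2-(triethylsilyloxy)vinyl]cyclohex-3-en-1-yl}oxy)dimethylsilane; 13 methyl acrylate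
Product: 14 methyl 3α-(tert-butyldimethylsilyloxy)-4β,5β-dimethyl-8α-(triethylsilyloxy)-Δ9(10)-octalin-7α-carboxylate (eremophilane numbering)
Conditions: methyl acrylate (excess), BHT (cat.), PhMe, 120 °C, sealed tube
Reagents that add atoms: none
Why: A concerted, asynchronous normal-demand Diels–Alder reaction in which the silyloxy group raises the diene HOMO and puts its largest coefficient on C5; the closest known reaction type is the thermal addition of acrylates to 1-silyloxy dienes built on 2-methylcyclohexenes to set an angular methyl. Ring B closes by the intermolecular [4+2] cycloaddition itself, as a six-membered ring through C5–C6 and C7–C8, and leaves the new alkene at C9=C10. The ortho regiochemistry follows from pairing C5 with the unsubstituted acrylate carbon, which is also the favourable way to make a quaternary carbon. C5 is set by C4: allylic 1,2-strain with the C5 methyl turns the C4 methyl pseudoaxial on the β face, the acrylate bonds anti to it on the α face, and the C5 methyl ends β and cis to the C4 methyl. C8 is set by the E geometry of the dienol ether together with suprafacial addition, so its oxygen is necessarily cis to the new C5–C6 bond (8α) whatever the endo/exo outcome. C7 follows the endo preference of the ester (7α), but it becomes trigonal in step 14, so an exo adduct converges on 21. The step therefore needs only π-facial selectivity at C5 and enough reactivity at a diene terminus with an inside methyl; excess dienophile, a radical inhibitor and a closed vessel serve the second need.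

Step 10
Reactants: 14 methyl 3α-(tert-butyldimethylsilyloxy)-4β,5β-dimethyl-8α-(triethylsilyloxy)-Δ9(10)-octalin-7α-carboxylate
Product: 16 3α-(tert-butyldimethylsilyloxy)-8α-(triethylsilyloxy)eremophil-9-en-11-ol (4β,5β-dimethyl; 7βH), via methyl ketone 15 (not isolated)
Conditions: MeMgBr (excess), THF, 0 °C → rt
Reagents that add atoms: methylmagnesium bromide, C[Mg]Br
Why: Double Grignard addition to an ester through the methyl ketone gives the C11 carbinol; both silyl ethers are inert to the reagent.

Step 11
Reactants: 16 3α-(tert-butyldimethylsilyloxy)-8α-(triethylsilyloxy)eremophil-9-en-11-ol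
Product: 17 3α-(tert-butyldimethylsilyloxy)eremophil-9-ene-8α,11-diol (4β,5β-dimethyl; 7βH)
Conditions: HF·pyridine, pyridine, THF, 0 °C
Reagents that add atoms: none
Why: Buffered fluoride removes the secondary triethylsilyl ether selectively in the presence of the bulkier tert-butyldimethylsilyl ether.

Step 12
Reactants: 17 3α-(tert-butyldimethylsilyloxy)eremophil-9-ene-8α,11-diol
Product: 18 3α-(tert-butyldimethylsilyloxy)-10αH-eremophilane-8α,11-diol (4β,5β-dimethyl; 7βH)
Conditions: H2 (1 atm), [Ir(cod)(PCy3)(py)]PF6 (cat.), CH2Cl2, rt
Reagents that add atoms: none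
Why: Hydroxyl-directed homogeneous hydrogenation; the cationic iridium complex binds the allylic 8α-hydroxyl and delivers both hydrogens to the α face of C9=C10, so C10–H is α and trans to the C5 methyl.

Step 13
Reactants: 18 3α-(tert-butyldimethylsilyloxy)-10αH-eremophilane-8α,11-diol
Product: 19 3α-(tert-butyldimethylsilyloxy)-11-hydroxy-10αH-eremophilan-8-one (4β,5β-dimethyl; 7βH)
Conditions: DMP, CH2Cl2, rt
Reagents that add atoms: none
Why: Dess–Martin oxidation of the secondary alcohol; the tertiary alcohol cannot be oxidised and the non-basic medium avoids retro-aldol cleavage of the β-hydroxy ketone.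

Step 14
Reactants: 19 3α-(tert-butyldimethylsilyloxy)-11-hydroxy-10αH-eremophilan-8-one
Product: 21 3α-(tert-butyldimethylsilyloxy)-10αH-eremophil-7(11)-en-8-one (4β,5β-dimethyl), via tertiary mesylate 20 (not isolated)
Conditions: MeSO2Cl, Et3N, DMAP (cat.), CH2Cl2, 0 °C → rt; then DBU, rt
Reagents that add atoms: none
Why: Dehydration of a β-hydroxy ketone by sulfonylation and E1cB elimination through the C7 enolate gives the conjugated isopropylidene; any isopropenyl isomer is drawn into conjugation by the same base, and C10 is not enolisable.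

Step 15
Reactants: 21 3α-(tert-butyldimethylsilyloxy)-10αH-eremophil-7(11)-en-8-one
Product: 22 3α-hydroxy-10αH-eremophil-7(11)-en-8-one (4β,5β-dimethyl)
Conditions: aq. HF, MeCN, rt
Reagents that add atoms: none
Why: Acidic fluoride cleaves the secondary tert-butyldimethylsilyl ether; the enone and the ring stereocentres are stable to it.

Step 16
Reactants: 23 (E)-non-3-en-2-one; 24 triethyl 4-phosphonocrotonate
Product: 25 ethyl (2E,4E,6E)-5-methyldodeca-2,4,6-trienoate
Conditions: LiN(SiMe3)2, THF, −78 °C → rt
Reagents that add atoms: none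
Why: Vinylogous Horner–Wadsworth–Emmons olefination of a methyl ketone by the γ-carbanion of the phosphonocrotonate; the all-E isomer is the thermodynamically preferred one, and 4Z material is removed by chromatography or equilibrated with a trace of iodine.

Step 17
Reactants: 25 ethyl (2E,4E,6E)-5-methyldodeca-2,4,6-trienoate
Product: 26 (2E,4E,6E)-5-methyldodeca-2,4,6-trienoic acid
Conditions: LiOH, THF/MeOH/H2O, rt; then dilute HCl
Reagents that add atoms: lithium hydroxide, [Li+].[OH-]
Why: Saponification of an ethyl ester under conditions that do not isomerise the conjugated triene.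

Step 18
Reactants: 22 3α-hydroxy-10αH-eremophil-7(11)-en-8-one; 26 (2E,4E,6E)-5-methyldodeca-2,4,6-trienoic acid
Product: 28 8-oxo-10αH-eremophil-7(11)-en-3α-yl (2E,4E,6E)-5-methyldodeca-2,4,6-trienoate (4β,5β-dimethyl), via mixed anhydride 27 (not isolated)
Conditions: 2,4,6-trichlorobenzoyl chloride, Et3N, PhMe, rt; then 22, DMAP, rt
Reagents that add atoms: none
Why: Yamaguchi esterification, a standard way to acylate a hindered secondary alcohol with a polyenoic acid; O3 is the only hydroxyl present and its configuration is untouched because the C–O bond is not broken.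

Step 19
Reactants: 28 8-oxo-10αH-eremophil-7(11)-en-3α-yl (2E,4E,6E)-5-methyldodeca-2,4,6-trienoate
Product: 30 9α-hydroxy-8-oxo-10αH-eremophil-7(11)-en-3α-yl (2E,4E,6E)-5-methyldodeca-2,4,6-trienoate (4β,5β-dimethyl; 3R,4R,5R,9S,10R), via sodium enolate 29 (not isolated)
Conditions: NaN(SiMe3)2, THF, −78 °C; 3-phenyl-2-(phenylsulfonyl)oxaziridine, −78 °C; aq. NH4Cl
Reagents that add atoms: 3-phenyl-2-(phenylsulfonyl)oxaziridine, O=S(=O)(c1ccccc1)N1OC1c1ccccc1
Why: Kinetic α′-enolisation of the enone, where C9 is the only α-carbon with hydrogen, followed by electrophilic hydroxylation with a sulfonyloxaziridine; the oxidant approaches C9 anti to the axial C5 methyl to give the equatorial 9α-alcohol, and it does not oxidise the triene.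

## Compound list

1 | 4-(tert-butyldimethylsilyloxy)cyclohexan-1-one | CC(C)(C)[Si](C)(C)OC1CCC(=O)CC1 | starting material
2 | lithium (R)-4-(tert-butyldimethylsilyloxy)cyclohex-1-en-1-olate | CC(C)(C)[Si](C)(C)O[C@@H]1CCC([O-])=CC1.[Li+] | intermediate
3 | (R)-tert-butyldimethyl{[4-(trimethylsilyloxy)cyclohex-3-en-1-yl]oxy}silane | CC(C)(C)[Si](C)(C)O[C@@H]1CCC(O[Si](C)(C)C)=CC1 | intermediate
4 | (R)-4-(tert-butyldimethylsilyloxy)cyclohex-2-en-1-one | CC(C)(C)[Si](C)(C)O[C@@H]1CCC(=O)C=C1 | intermediate
5 | (R)-4-(tert-butyldimethylsilyloxy)-2-iodocyclohex-2-en-1-one | CC(C)(C)[Si](C)(C)O[C@@H]1CCC(=O)C(I)=C1 | intermediate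
6 | (R)-4-(tert-butyldimethylsilyloxy)-2-methylcyclohex-2-en-1-one | CC(C)(C)[Si](C)(C)O[C@@H]1CCC(=O)C(C)=C1 | intermediate
7 | lithium (3R,4R)-4-(tert-butyldimethylsilyloxy)-2,3-dimethylcyclohex-1-en-1-olate | CC(C)(C)[Si](C)(C)O[C@@H]1CCC([O-])=C(C)[C@H]1C.[Li+] | intermediate
8 | (3R,4R)-4-(tert-butyldimethylsilyloxy)-2,3-dimethylcyclohex-1-en-1-yl trifluoromethanesulfonate | CC(C)(C)[Si](C)(C)O[C@@H]1CCC(OS(=O)(=O)C(F)(F)F)=C(C)[C@H]1C | intermediate
9 | (E)-2-(2-ethoxyvinyl)-4,4,5,5-tetramethyl-1,3,2-dioxaborolane | CCO/C=C/B1OC(C)(C)C(C)(C)O1 | starting material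
10 | tert-butyl({(1R,2R)-4-[(E)-2-ethoxyvinyl]-2,3-dimethylcyclohex-3-en-1-yl}oxy)dimethylsilane | CC(C)(C)[Si](C)(C)O[C@@H]1CCC(/C=C/OCC)=C(C)[C@H]1C | intermediate
11 | 2-[(3R,4R)-4-(tert-butyldimethylsilyloxy)-2,3-dimethylcyclohex-1-en-1-yl]acetaldehyde | CC(C)(C)[Si](C)(C)O[C@@H]1CCC(CC=O)=C(C)[C@H]1C | intermediate
12 | tert-butyl({(1R,2R)-2,3-dimethyl-4-[(E)-2-(triethylsilyloxy)vinyl]cyclohex-3-en-1-yl}oxy)dimethylsilane (ring A dienol ether: 3α-silyloxy, 4β-methyl, diene C8=C9–C10=C5) | CC(C)(C)[Si](C)(C)O[C@@H]1CCC(/C=C/O[Si](CC)(CC)CC)=C(C)[C@H]1C | intermediate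
13 | methyl acrylate | C=CC(=O)OC | starting material
14 | methyl 3α-(tert-butyldimethylsilyloxy)-4β,5β-dimethyl-8α-(triethylsilyloxy)-Δ9(10)-octalin-7α-carboxylate | CC(C)(C)[Si](C)(C)O[C@@H]1CCC2=C[C@H](O[Si](CC)(CC)CC)[C@H](C(=O)OC)C[C@]2(C)[C@H]1C | intermediate
15 | 7α-acetyl-3α-(tert-butyldimethylsilyloxy)-4β,5β-dimethyl-8α-(triethylsilyloxy)-Δ9(10)-octalin | CC(C)(C)[Si](C)(C)O[C@@H]1CCC2=C[C@H](O[Si](CC)(CC)CC)[C@H](C(C)=O)C[C@]2(C)[C@H]1C | intermediate
16 | 3α-(tert-butyldimethylsilyloxy)-8α-(triethylsilyloxy)eremophil-9-en-11-ol (4β,5β-dimethyl; 7βH) | CC(C)(C)[Si](C)(C)O[C@@H]1CCC2=C[C@H](O[Si](CC)(CC)CC)[C@H](C(C)(C)O)C[C@]2(C)[C@H]1C | intermediate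
17 | 3α-(tert-butyldimethylsilyloxy)eremophil-9-ene-8α,11-diol (4β,5β-dimethyl; 7βH) | CC(C)(C)[Si](C)(C)O[C@@H]1CCC2=C[C@H](O)[C@H](C(C)(C)O)C[C@]2(C)[C@H]1C | intermediate
18 | 3α-(tert-butyldimethylsilyloxy)-10αH-eremophilane-8α,11-diol (4β,5β-dimethyl; 7βH) | CC(C)(C)[Si](C)(C)O[C@@H]1CC[C@H]2C[C@H](O)[C@H](C(C)(C)O)C[C@]2(C)[C@H]1C | intermediate
19 | 3α-(tert-butyldimethylsilyloxy)-11-hydroxy-10αH-eremophilan-8-one (4β,5β-dimethyl; 7βH) | CC(C)(C)[Si](C)(C)O[C@@H]1CC[C@H]2CC(=O)[C@H](C(C)(C)O)C[C@]2(C)[C@H]1C | intermediate
20 | 3α-(tert-butyldimethylsilyloxy)-8-oxo-10αH-eremophilan-11-yl methanesulfonate | CC(C)(C)[Si](C)(C)O[C@@H]1CC[C@H]2CC(=O)[C@H](C(C)(C)OS(C)(=O)=O)C[C@]2(C)[C@H]1C | intermediate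
21 | 3α-(tert-butyldimethylsilyloxy)-10αH-eremophil-7(11)-en-8-one (4β,5β-dimethyl) | CC(C)(C)[Si](C)(C)O[C@@H]1CC[C@H]2CC(=O)C(=C(C)C)C[C@]2(C)[C@H]1C | intermediate
22 | 3α-hydroxy-10αH-eremophil-7(11)-en-8-one (4β,5β-dimethyl) | O[C@@H]1CC[C@H]2CC(=O)C(=C(C)C)C[C@]2(C)[C@H]1C | intermediate
23 | (E)-non-3-en-2-one | CCCCC/C=C/C(C)=O | starting material
24 | triethyl 4-phosphonocrotonate | CCOC(=O)/C=C/CP(=O)(OCC)OCC | starting material
25 | ethyl (2E,4E,6E)-5-methyldodeca-2,4,6-trienoate | CCCCC/C=C/C(C)=C/C=C/C(=O)OCC | intermediate
26 | (2E,4E,6E)-5-methyldodeca-2,4,6-trienoic acid | CCCCC/C=C/C(C)=C/C=C/C(=O)O | intermediate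
27 | (2E,4E,6E)-5-methyldodeca-2,4,6-trienoic 2,4,6-trichlorobenzoic anhydride | CCCCC/C=C/C(C)=C/C=C/C(=O)OC(=O)c1c(Cl)cc(Cl)cc1Cl | intermediate
28 | 8-oxo-10αH-eremophil-7(11)-en-3α-yl (2E,4E,6E)-5-methyldodeca-2,4,6-trienoate (4β,5β-dimethyl) | CCCCC/C=C/C(C)=C/C=C/C(=O)O[C@@H]1CC[C@H]2CC(=O)C(=C(C)C)C[C@]2(C)[C@H]1C | intermediate
29 | sodium 8(9)-enolate of 28 | CCCCC/C=C/C(C)=C/C=C/C(=O)O[C@@H]1CC[C@H]2C=C([O-])C(=C(C)C)C[C@]2(C)[C@H]1C.[Na+] | intermediate
30 | 9α-hydroxy-8-oxo-10αH-eremophil-7(11)-en-3α-yl (2E,4E,6E)-5-methyldodeca-2,4,6-trienoate (4β,5β-dimethyl; 3R,4R,5R,9S,10R) | CCCCC/C=C/C(C)=C/C=C/C(=O)O[C@@H]1CC[C@H]2[C@H](O)C(=O)C(=C(C)C)C[C@]2(C)[C@H]1C | target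

## Step count and least certain steps

Total: 19 steps. Longest linear sequence: 17 steps (1 to 30 through steps 1–15, 18 and 19); the acid 26 takes two further steps.

Step 9 (key step). Three things can go wrong.
- The cycloaddition may be too slow at a diene terminus that carries an inside methyl, and forcing it invites a [1,5]-hydrogen shift from that methyl into the diene and polymerisation of the acrylate.
- Only the E isomer of 12 can reach the s-cis form, so any Z material from step 8 is lost to the reaction.
- Facial selectivity at C5 may be poor, because in the conformer with the C4 methyl pseudoaxial the C3 silyloxy group is axial on the α face and opposes the intended approach.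

The fallback gives up the cycloaddition and sets out from 6. The enolate 7 is made as in step 5 and, instead of being triflated, is added to 3-(trimethylsilyl)but-3-en-2-one to give the Michael adduct 4-(tert-butyldimethylsilyloxy)-2,3-dimethyl-2-[3-oxo-2-(trimethylsilyl)butyl]cyclohexan-1-one F1. NaOMe in MeOH removes the silyl group and closes the aldol condensation (Robinson annulation) to 3α-(tert-butyldimethylsilyloxy)-4β,5β-dimethyl-Δ9(10)-octal-8-one F2. Li in NH3 with t-BuOH gives the trans-fused 3α-(tert-butyldimethylsilyloxy)-4β,5β-dimethyl-10αH-decal-8-one F3. Kinetic enolisation with LiN(iPr)2 toward C7, transmetalation with ZnCl2 and aldol addition to acetone return to the route at 19.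

Step 7. During hydrolysis the ring double bond may move into conjugation with the aldehyde (protonation at C5 instead of C9, or later isomerisation), which would make the enolisation of step 8 regiochemically ambiguous. The fallback sets out from 8 and avoids acid. Coupling with potassium vinyltrifluoroborate (PdCl2(dppf), Et3N, n-PrOH) gives tert-butyl{[(1R,2R)-2,3-dimethyl-4-vinylcyclohex-3-en-1-yl]oxy}dimethylsilane F4. Hydroboration of the vinyl group with 9-BBN and oxidation with NaBO3 gives 2-[(3R,4R)-4-(tert-butyldimethylsilyloxy)-2,3-dimethylcyclohex-1-en-1-yl]ethan-1-ol F5. Dess–Martin oxidation returns to the route at 11.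

Step 12. Hydrogenation of the trisubstituted ring-fusion alkene beside a quaternary carbon may stall, or the iridium hydride may isomerise the allylic alcohol to the saturated ketone without stereocontrol at C10. The fallback sets out from 17. MnO2 oxidises the allylic alcohol to 3α-(tert-butyldimethylsilyloxy)-11-hydroxyeremophil-9-en-8-one F6, and Li in NH3 at −78 °C with an NH4Cl quench reduces the enone, with axial protonation at C10 giving the trans fusion, to return at 19.

Step 19. The amide base or the enolate may attack the trienoate (conjugate addition, or deprotonation at its 5-methyl group), and the hydroxylation may show incomplete facial selectivity. The fallback moves the hydroxylation before the esterification and sets out from 21: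
- The same enolate oxidation on 21 gives 3α-(tert-butyldimethylsilyloxy)-9α-hydroxy-10αH-eremophil-7(11)-en-8-one F7.
- Allyl chloroformate, pyridine and DMAP give its 9-O-allyl carbonate F8.
- Aqueous HF in MeCN gives 9α-(allyloxycarbonyloxy)-3α-hydroxy-10αH-eremophil-7(11)-en-8-one F9.
- Esterification with 26 as in step 18 gives the 9-O-allyloxycarbonyl derivative of the target F10.
- Pd(PPh3)4 with dimedone in THF removes the carbonate and arrives at 30.

Step 1. Enantioselection in the deprotonation may be incomplete, which would limit the enantiomeric purity of every later compound. The fallback replaces desymmetrisation by catalytic asymmetric reduction. It sets out from commercial 1,4-dioxaspiro[4.5]dec-6-en-8-one F11, which is reduced with BH3·SMe2 and the (S)-2-methyl-CBS-oxazaborolidine to (R)-1,4-dioxaspiro[4.5]dec-6-en-8-ol F12. Silylation with t-BuMe2SiCl and imidazole gives (R)-tert-butyl(1,4-dioxaspiro[4.5]dec-6-en-8-yloxy)dimethylsilane F13, and hydrolysis of the ketal with pyridinium tosylate in wet acetone returns to the route at 4.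

Step 16. Geometric control at the new trisubstituted C4=C5 alkene may be poor, leaving a mixture that is hard to separate. The fallback builds that alkene by carbometalation. It sets out from commercial (E)-oct-2-enal F14, which lithiated (trimethylsilyl)diazomethane converts (Colvin rearrangement) into (E)-non-3-en-1-yne F15. Methylalumination with AlMe3 and Cp2ZrCl2 (cat.) followed by iodine gives (1E,3E)-1-iodo-2-methylnona-1,3-diene F16, and a Heck reaction with ethyl acrylate (Pd(OAc)2, Et3N, MeCN) returns to the route at 25.

## Further compounds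

F1 | step 9 | 4-(tert-butyldimethylsilyloxy)-2,3-dimethyl-2-[3-oxo-2-(trimethylsilyl)butyl]cyclohexan-1-one (2,3-cis-dimethyl, 3,4-trans; mixture at the silyl-bearing carbon) | CC(C)(C)[Si](C)(C)O[C@@H]1CCC(=O)[C@](C)(CC(C(C)=O)[Si](C)(C)C)[C@H]1C
F2 | step 9 | 3α-(tert-butyldimethylsilyloxy)-4β,5β-dimethyl-Δ9(10)-octal-8-one | CC(C)(C)[Si](C)(C)O[C@@H]1CCC2=CC(=O)CC[C@]2(C)[C@H]1C
F3 | step 9 | 3α-(tert-butyldimethylsilyloxy)-4β,5β-dimethyl-10αH-decal-8-one | CC(C)(C)[Si](C)(C)O[C@@H]1CC[C@H]2CC(=O)CC[C@]2(C)[C@H]1C
F4 | step 7 | tert-butyl{[(1R,2R)-2,3-dimethyl-4-vinylcyclohex-3-en-1-yl]oxy}dimethylsilane | CC(C)(C)[Si](C)(C)O[C@@H]1CCC(C=C)=C(C)[C@H]1C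
F5 | step 7 | 2-[(3R,4R)-4-(tert-butyldimethylsilyloxy)-2,3-dimethylcyclohex-1-en-1-yl]ethan-1-ol | CC(C)(C)[Si](C)(C)O[C@@H]1CCC(CCO)=C(C)[C@H]1C
F6 | step 12 | 3α-(tert-butyldimethylsilyloxy)-11-hydroxyeremophil-9-en-8-one (4β,5β-dimethyl; 7βH) | CC(C)(C)[Si](C)(C)O[C@@H]1CCC2=CC(=O)[C@H](C(C)(C)O)C[C@]2(C)[C@H]1C
F7 | step 19 | 3α-(tert-butyldimethylsilyloxy)-9α-hydroxy-10αH-eremophil-7(11)-en-8-one | CC(C)(C)[Si](C)(C)O[C@@H]1CC[C@H]2[C@H](O)C(=O)C(=C(C)C)C[C@]2(C)[C@H]1C
F8 | step 19 | allyl 3α-(tert-butyldimethylsilyloxy)-8-oxo-10αH-eremophil-7(11)-en-9α-yl carbonate | CC(C)(C)[Si](C)(C)O[C@@H]1CC[C@H]2[C@H](OC(=O)OCC=C)C(=O)C(=C(C)C)C[C@]2(C)[C@H]1C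
F9 | step 19 | allyl 3α-hydroxy-8-oxo-10αH-eremophil-7(11)-en-9α-yl carbonate | O[C@@H]1CC[C@H]2[C@H](OC(=O)OCC=C)C(=O)C(=C(C)C)C[C@]2(C)[C@H]1C
F10 | step 19 | 9α-(allyloxycarbonyloxy)-8-oxo-10αH-eremophil-7(11)-en-3α-yl (2E,4E,6E)-5-methyldodeca-2,4,6-trienoate | CCCCC/C=C/C(C)=C/C=C/C(=O)O[C@@H]1CC[C@H]2[C@H](OC(=O)OCC=C)C(=O)C(=C(C)C)C[C@]2(C)[C@H]1C
F11 | step 1 | 1,4-dioxaspiro[4.5]dec-6-en-8-one | O=C1C=CC2(CC1)OCCO2
F12 | step 1 | (R)-1,4-dioxaspiro[4.5]dec-6-en-8-ol | O[C@@H]1CCC2(OCCO2)C=C1
F13 | step 1 | (R)-tert-butyl(1,4-dioxaspiro[4.5]dec-6-en-8-yloxy)dimethylsilane | CC(C)(C)[Si](C)(C)O[C@@H]1CCC2(OCCO2)C=C1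
F14 | step 16 | (E)-oct-2-enal | CCCCC/C=C/C=O
F15 | step 16 | (E)-non-3-en-1-yne | CCCCC/C=C/C#C
F16 | step 16 | (1E,3E)-1-iodo-2-methylnona-1,3-diene | CCCCC/C=C/C(C)=C/I
A1 | alternative 1 | (5E,9Z)-9-(tert-butyldimethylsilyloxy)-5-methyl-2-oxoundeca-5,9-dienal | O=CC(=O)CC/C(C)=C/CC/C(O[Si](C)(C)C(C)(C)C)=C/C
A2 | alternative 1 | 9α-hydroxy-4β,5β-dimethyl-10αH-decalin-3,8-dione (eremophilane numbering) | O=C1CC[C@H]2[C@H](O)C(=O)CC[C@]2(C)[C@H]1C
A3 | alternative 2 | 2-methoxy-5-methyl-1,4-benzoquinone | COC1=CC(=O)C(C)=CC1=O
A4 | alternative 2 | (Z)-3-(triisopropylsilyloxy)penta-1,3-diene | C=C/C(O[Si](C(C)C)(C(C)C)C(C)C)=C/C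
A5 | alternative 2 | cis-fused endo adduct: 8-methoxy-4α,5β-dimethyl-3-(triisopropylsilyloxy)-10βH-octalin-2,7-diene-6,9-dione (eremophilane numbering) | CC(C)[Si](C(C)C)(C(C)C)OC1=CC[C@@H]2C(=O)C(OC)=CC(=O)[C@]2(C)[C@@H]1C
A6 | alternative 3 | (1E,3E,5S)-5-(tert-butyldimethylsilyloxy)-5-{2-[(E)-3-methyl-5-oxopent-3-en-1-yl]-1,3-dithian-2-yl}penta-1,3-dien-1-yl pivalate | O=C/C=C(\C)CCC1(SCCCS1)[C@@H](O[Si](C)(C)C(C)(C)C)/C=C/C=C/OC(=O)C(C)(C)C
A7 | alternative 3 | trans-fused Δ1-octalin: 3β-pivaloyloxy, 4β-formyl, 5β-methyl, 9α-(tert-butyldimethylsilyloxy), 8,8-(propane-1,3-diyldithio), 10αH | CC(C)(C)C(=O)O[C@H]1C=C[C@H]2[C@H](O[Si](C)(C)C(C)(C)C)C3(SCCCS3)CC[C@]2(C)[C@H]1C=O
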